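The 6 questions come down to one fork: what does a molecule of Q meet first?

| flask | Q | X | remark | time |
|---|---|---|---|---|
| south | 10 mM | 0.58 equiv | run made earlier |  |
| north | 10 mM | 0.95 equiv | run made earlier |  |
| ochre | 10 mM | 0.600 equiv |  | 3.0 min |
| red | 10 mM | 0.720 equiv |  | 3.0 min |
| grey | 10 mM | 0.500 equiv |  | 3.0 min |

- south (time / s: Q / %, E / %): 25.0: 51.3, 9.9; 50.0: 33.1, 15.3; 60.0: 28.8, 16.5; 90.0: 21.2, 20.2
- north (time / s: Q / %, E / %): 12.0: 66.5, 9.9; 30.0: 42.7, 17.5; 60.0: 24.8, 26.0; 90.0: 16.3, 30.6

(readings scatter by 0.5 percentage points)

1. which of these there is most of at the end, counted by the Q in it, ochre (Q / E)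
2. which of these there is most of at the end, counted by the Q in it, red (Q / E)
3. which of these there is most of at the end, counted by the Q in it, grey (Q / E)
4. final amount of the leader among these, as a percentage of the Q charged, in ochre
5. final amount of the leader among these, as a percentage of the Q charged, in red
6. final amount of the leader among these, as a percentage of the Q charged, in grey

- percentages count the Q that a species holds: one L counts as two
- what may be going on: Q + X -> E + G; 2 Q -> L

A molecule of Q can go with X to E, or with a second Q to L, so I need two waiting times at the start of grey: the time to X and the time to a partner Q. The first reading of the north run gives both, taking X as charged, which overstates it a little. By 12.0 s, Q stands at 66.5 % and E at 9.9 %, so the rest of the lost Q, 23.6 %, went to L.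

For a purely second-order loss, the mean of Q squared over an interval is the product of its first and last values, and I use that here as an approximation. That gives a time to a partner of 33.8 s. Using the mean of Q and scaling X to grey's charge gives a time to X of 192 s. Their quotient is the fork ratio, the odds at the start of grey that a Q goes to L against E, which reads here as 5.67. It is a working form of the selectivity factor.

Counting the partner wait alone, I reckon grey's Q at 15.8 % by 3.0 min. Counting the X wait with X unspent, I reckon its E at 32.5 %. Each figure leaves out a further drain, so I take both as rough high estimates, and with E above Q I expect E to lead.

The forecast agrees on the leader, “E leads Q in all three”, and gives E as 25.7 % in ochre, 29.9 % in red and 22 % in grey, the last below my high estimate.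

The flasks give E 25.6 % against Q 9.65 % in ochre, 29.8 % against 8.62 % in red, and 21.9 % against 10.6 % in grey.

    Q + X → E + G (k = 1.10 /M/s)
    2 Q → L (k = 1.50 /M/s)

The main reason for the gap between red's E and grey's is the difference in equivalents of X: with that difference taken away, red's E is 21.9 % instead of 29.8 %. This speaks of the gap alone, not of the size of E itself. Charged at 4.0 mM of Q, with the same equivalents, grey's neighbour keeps the fork ratio at 5.67, but the time to X stretches to 479 s, so its 3.0 min counts as 1.20 min of grey. It gives Q 25.7 % and E 15.9 %, with Q ahead.

Readings and results come from a simulation on assumed constants.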